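**Retrosynthetic overview** (carotenoid numbering: ring C1 = CMe2, C3 = carbinol, C5 = methyl-bearing sp2 carbon, C6 = alkynyl-bearing sp2 carbon; alkyne C7≡C8; chain C9 to C15, then C15' down to C10' = CH2OH)
1. Last skeletal bond is C8–C9: Sonogashira coupling of the free ethynyl ring with a C9–C10' pentaenyl bromide, then removal of one silyl ether.
2. The pentaenyl bromide is built only by stereospecific metalations and cross-couplings: C13'=C14' and C13=C14 by methylalumination, C15=C15' from a distannylethene, C11=C12 by hydrozirconation, C9=C10 from (E)-2-bromo-1-iodopropene.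
3. The strategy rests on the tetrasubstituted ring alkene C5=C6, conjugated to C7≡C8 and bonded through C6 to the quaternary C1. Cutting C1–C6 gives an acyclic dienyne in which a C1 cation is captured by C6 of the enyne alkene.
4. The acyclic precursor takes C3 from (S)-epichlorohydrin: C1/C2 by cuprate opening, C5/C6 by acetylide opening, the C5 methyl by methylalumination, C7/C8 by Sonogashira coupling.
5. There is one ring; it is closed once, in step 7.

Key step: step 7

Assumption: the secondary C3 hydroxyl needs no protection in steps 18 and 19, and (4R,6R)-4-hydroxy-2,2,6-trimethylcyclohexan-1-one, used only in a fallback, is taken as a purchasable chiral building block.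

**Ring fragment**

Step 1
Reactants: 1 (S)-epichlorohydrin; 2 isopropenylmagnesium bromide
Product: 3 (2S)-1-chloro-4-methylpent-4-en-2-ol
Conditions: CuI (10 mol%), THF, −40 → −20 °C; aq. NH4Cl
Reagents that add atoms: none
Why: Copper-catalysed Grignard opening of the epoxide (SN2 at the oxirane CH2) should outpace chloride displacement, and since no bond to the carbinol carbon is touched the centre of 1 is carried over unchanged.

Step 2
Reactants: 3 (2S)-1-chloro-4-methylpent-4-en-2-ol
Product: 4 (2S)-2-(2-methylprop-2-en-1-yl)oxirane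
Conditions: NaOH (powdered), Et2O, 0 °C → rt; careful distillation (volatile)
Reagents that add atoms: none
Why: Intramolecular Williamson etherification: the alkoxide displaces the primary chloride, the C–O bond at the stereocentre stays intact, and the electrophilic CH2 is moved to the other side of the carbinol.

Step 3
Reactants: 4 (2S)-2-(2-methylprop-2-en-1-yl)oxirane
Product: 5 (4S)-6-methylhept-6-en-1-yn-4-ol
Conditions: LiC≡CH·H2NCH2CH2NH2, DMSO, 0 °C → rt; aq. NH4Cl
Reagents that add atoms: lithium acetylide–ethylenediamine complex, [Li]C#C.NCCN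
Why: SN2 opening of a terminal epoxide by an acetylide occurs at the unsubstituted carbon, so the secondary carbinol keeps its configuration.

Step 4
Reactants: 5 (4S)-6-methylhept-6-en-1-yn-4-ol
Product: 6 tert-butyl{[(4S)-6-methylhept-6-en-1-yn-4-yl]oxy}diphenylsilane
Conditions: TBDPSCl, imidazole, DMF, rt
Reagents that add atoms: tert-butyl(chloro)diphenylsilane, CC(C)(C)[Si](Cl)(c1ccccc1)c1ccccc1
Why: Standard silylation of a secondary alcohol; the bulky, weakly basic TBDPS ether is chosen to withstand the acid of step 7.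

Step 5
Reactants: 6 tert-butyl{[(4S)-6-methylhept-6-en-1-yn-4-yl]oxy}diphenylsilane
Product: 8 tert-butyl{[(1E,4S)-1-iodo-2,6-dimethylhepta-1,6-dien-4-yl]oxy}diphenylsilane, via alkenyldimethylalane 7 (not isolated)
Conditions: Me3Al, Cp2ZrCl2 (25 mol%), CH2Cl2, 0 °C → rt; then I2, THF, −30 → 0 °C
Reagents that add atoms: trimethylaluminium, C[Al](C)C; iodine, II
Why: Zirconium-catalysed methylalumination (Negishi carboalumination) adds methyl and aluminium syn across the terminal alkyne with methyl on the internal carbon, and iodinolysis with retention should give the (E)-iodide; the 1,1-disubstituted alkene and the silyl ether are inert.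

Step 6
Reactants: 8 tert-butyl{[(1E,4S)-1-iodo-2,6-dimethylhepta-1,6-dien-4-yl]oxy}diphenylsilane; 9 (triisopropylsilyl)acetylene
Product: 10 tert-butyl{[(3E,6S)-4,8-dimethyl-1-[tri(propan-2-yl)silyl]nona-3,8-dien-1-yn-6-yl]oxy}diphenylsilane
Conditions: Pd(PPh3)2Cl2 (3 mol%), CuI (6 mol%), Et3N, THF, rt
Reagents that add atoms: none
Why: Sonogashira coupling of an alkenyl iodide with a terminal alkyne proceeds with retention of alkene geometry and installs C7≡C8 with an acid-resistant silyl cap.

Step 7
Reactants: 10 tert-butyl{[(3E,6S)-4,8-dimethyl-1-[tri(propan-2-yl)silyl]nona-3,8-dien-1-yn-6-yl]oxy}diphenylsilane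
Product: 13 tert-butyl{[(1R)-3,5,5-trimethyl-4-{[tri(propan-2-yl)silyl]ethynyl}cyclohex-3-en-1-yl]oxy}diphenylsilane, via tertiary C1 cation 11 (not isolated), via cyclised C5 cation 12 (not isolated)
Conditions: HNTf2 (20 mol%), CH2Cl2, −78 → −30 °C; Et3N quench
Reagents that add atoms: none
Why: Proposed new method: the acid protonates the isolated 1,1-disubstituted alkene at its CH2 terminus to give tertiary cation 11 at C1, C6 of the enyne alkene attacks it in a 6-endo, Markovnikov closure that forms the C1–C6 bond and the only ring and leaves tertiary C5 cation 12, and loss of the now propargylic C6 proton gives the tetrasubstituted conjugated enyne 13. The closest known reaction is the Brønsted-acid cyclisation of pseudoionone to β-ionone, a cation–olefin cyclisation with the same C1 cation and the same C5=C6 terminating alkene; a 1,3-enyne as terminator and a C3 silyloxy group on the tether have not been shown. The ring should close through a chair-like transition state with the C3 silyloxy group equatorial; no new stereocentre survives because the C6 centre of 12 is destroyed on elimination, and no bond at C3 is made or broken, so the configuration from 1 is retained (the descriptor changes from S in 10 to R in 13 only because the CIP ranking of the two CH2 arms is reversed). Two selectivities are needed: protonation of the isopropenyl group and not of the enyne, which the electron-poor silyl-capped alkyne secures by deactivating C5=C6 (the bulky silyl group also blocks protodesilylation), and proton loss from C6 and not from C4 or the C5 methyl, which is secured thermodynamically because the acid re-protonates the unconjugated isomers back to 12 and only the C5=C6 isomer gains enyne conjugation. The competing 5-exo closure would place the charge on a secondary propargylic carbon and join two fully substituted carbons, so it is disfavoured electronically and sterically.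

Step 8
Reactants: 13 tert-butyl{[(1R)-3,5,5-trimethyl-4-{[tri(propan-2-yl)silyl]ethynyl}cyclohex-3-en-1-yl]oxy}diphenylsilane
Product: 14 (1R)-4-ethynyl-3,5,5-trimethylcyclohex-3-en-1-ol
Conditions: TBAF, THF, 0 °C → rt
Reagents that add atoms: none
Why: Fluoride desilylation cleaves both the alkynyl C–Si and the O–Si bond without touching the stereocentre or the enyne.

**Pentaenyl fragment**

Step 9
Reactants: 15 pent-4-yn-1-ol
Product: 17 (4E)-5-iodo-4-methylpent-4-en-1-ol, via alkenylalane alkoxide 16 (not isolated)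
Conditions: Me3Al, Cp2ZrCl2 (25 mol%), CH2Cl2, 0 °C → rt; then I2, THF, −30 → 0 °C
Reagents that add atoms: trimethylaluminium, C[Al](C)C; iodine, II
Why: Negishi carboalumination of the aluminium alkoxide of the alkynol (syn addition, methyl to the internal carbon) followed by iodinolysis with retention should set the C13'=C14' geometry as E.

Step 10
Reactants: 17 (4E)-5-iodo-4-methylpent-4-en-1-ol
Product: 18 tert-butyl{[(4E)-5-iodo-4-methylpent-4-en-1-yl]oxy}dimethylsilane
Conditions: TBSCl, imidazole, CH2Cl2, rt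
Reagents that add atoms: tert-butyl(chloro)dimethylsilane, CC(C)(C)[Si](C)(C)Cl
Why: Standard silylation of the primary alcohol protects C10'–OH from the organometallic steps that follow.

Step 11
Reactants: 18 tert-butyl{[(4E)-5-iodo-4-methylpent-4-en-1-yl]oxy}dimethylsilane
Product: 19 tert-butyldimethyl{[(4E,6E)-4-methyl-7-(tributylstannyl)hepta-4,6-dien-1-yl]oxy}silane
Conditions: (E)-Bu3SnCH=CHSnBu3 (3 equiv), PdCl2(MeCN)2 (5 mol%), DMF, rt, dark
Reagents that add atoms: (E)-1,2-bis(tributylstannyl)ethene, CCCC[Sn](CCCC)(CCCC)/C=C/[Sn](CCCC)(CCCC)CCCC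
Why: Stille coupling with retention at both partners delivers the (E)-C15=C15' unit, and the excess of distannane should hold the reaction at mono-coupling.

Step 12
Reactants: 20 prop-2-yn-1-ol
Product: 22 (2E)-3-iodo-2-methylprop-2-en-1-ol, via alkenylalane alkoxide 21 (not isolated)
Conditions: Me3Al, Cp2ZrCl2 (25 mol%), CH2Cl2, 0 °C → rt; then I2, THF, −30 → 0 °C
Reagents that add atoms: trimethylaluminium, C[Al](C)C; iodine, II
Why: Negishi carboalumination–iodinolysis of propargyl alcohol gives the (E)-iodide that carries C12, C13 with its methyl, and C14.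

Step 13
Reactants: 19 tert-butyldimethyl{[(4E,6E)-4-methyl-7-(tributylstannyl)hepta-4,6-dien-1-yl]oxy}silane; 22 (2E)-3-iodo-2-methylprop-2-en-1-ol
Product: 23 (2E,4E,6E)-10-{[tert-butyl(dimethyl)silyl]oxy}-2,7-dimethyldeca-2,4,6-trien-1-ol
Conditions: PdCl2(MeCN)2 (5 mol%), DMF, rt, dark
Reagents that add atoms: none
Why: Stille coupling of a dienylstannane with an alkenyl iodide forms the C14–C15 bond with retention of all three alkene geometries and tolerates the free allylic alcohol.

Step 14
Reactants: 23 (2E,4E,6E)-10-{[tert-butyl(dimethyl)silyl]oxy}-2,7-dimethyldeca-2,4,6-trien-1-ol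
Product: 24 (2E,4E,6E)-10-{[tert-butyl(dimethyl)silyl]oxy}-2,7-dimethyldeca-2,4,6-trienal
Conditions: MnO2, CH2Cl2, rt, dark
Reagents that add atoms: none
Why: MnO2 oxidises the allylic alcohol selectively to the enal under neutral conditions that leave the triene geometry and the silyl ether alone.

Step 15
Reactants: 24 (2E,4E,6E)-10-{[tert-butyl(dimethyl)silyl]oxy}-2,7-dimethyldeca-2,4,6-trienal
Product: 25 tert-butyl{[(4E,6E,8E)-4,9-dimethylundeca-4,6,8-trien-10-yn-1-yl]oxy}dimethylsilane
Conditions: MeC(O)C(N2)P(O)(OMe)2, K2CO3, MeOH, 0 °C → rt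
Reagents that add atoms: dimethyl (1-diazo-2-oxopropyl)phosphonate, CC(=O)C(=[N+]=[N-])P(=O)(OC)OC
Why: Ohira–Bestmann (Seyferth–Gilbert) homologation converts the α-methyl enal into the terminal enyne, adding C11 without touching the alkene geometries.

Step 16
Reactants: 26 propyne
Product: 27 (1E)-2-bromo-1-iodoprop-1-ene
Conditions: IBr, CH2Cl2, −78 °C
Reagents that add atoms: iodine monobromide, IBr
Why: Electrophilic anti addition of iodine monobromide to a terminal alkyne places iodine on the terminal carbon and bromide on the internal one, which fixes the two halogens trans.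

Step 17
Reactants: 25 tert-butyl{[(4E,6E,8E)-4,9-dimethylundeca-4,6,8-trien-10-yn-1-yl]oxy}dimethylsilane; 27 (1E)-2-bromo-1-iodoprop-1-ene
Product: 30 {[(4E,6E,8E,10E,12E)-13-bromo-4,9-dimethyltetradeca-4,6,8,10,12-pentaen-1-yl]oxy}(tert-butyl)dimethylsilane, via alkenylzirconocene chloride 28 (not isolated), via alkenylzinc chloride 29 (not isolated)
Conditions: Cp2Zr(H)Cl, THF, rt; ZnCl2; then 27, Pd(PPh3)4 (5 mol%), 0 °C → rt, dark
Reagents that add atoms: none
Why: Syn hydrozirconation of the terminal alkyne sets C11=C12 as E, and Negishi coupling of the derived alkenylzinc should occur selectively at the C–I bond of 27 with retention, leaving the C9 bromide trans to C11.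

**Assembly**

Step 18
Reactants: 14 (1R)-4-ethynyl-3,5,5-trimethylcyclohex-3-en-1-ol; 30 {[(4E,6E,8E,10E,12E)-13-bromo-4,9-dimethyltetradeca-4,6,8,10,12-pentaen-1-yl]oxy}(tert-butyl)dimethylsilane
Product: 31 (1R)-4-[(3E,5E,7E,9E,11E)-15-{[tert-butyl(dimethyl)silyl]oxy}-3,7,12-trimethylpentadeca-3,5,7,9,11-pentaen-1-yn-1-yl]-3,5,5-trimethylcyclohex-3-en-1-ol
Conditions: Pd(PPh3)4 (5 mol%), CuI (10 mol%), iPr2NH, THF, rt → 40 °C, degassed, dark
Reagents that add atoms: none
Why: Sonogashira coupling of the terminal alkyne with the alkenyl bromide forms C8–C9 with retention, so C9=C10 is E, and it tolerates the free secondary alcohol.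

Step 19
Reactants: 31 (1R)-4-[(3E,5E,7E,9E,11E)-15-{[tert-butyl(dimethyl)silyl]oxy}-3,7,12-trimethylpentadeca-3,5,7,9,11-pentaen-1-yn-1-yl]-3,5,5-trimethylcyclohex-3-en-1-ol
Product: 32 (1R)-4-[(3E,5E,7E,9E,11E)-15-hydroxy-3,7,12-trimethylpentadeca-3,5,7,9,11-pentaen-1-yn-1-yl]-3,5,5-trimethylcyclohex-3-en-1-ol (CNP0344116.1)
Conditions: TBAF, THF, 0 °C, dark
Reagents that add atoms: none
Why: Fluoride cleavage of the primary silyl ether is neutral to the acid- and light-sensitive pentaenyne and should release the target.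

**Compound list**
1 | (S)-epichlorohydrin | ClC[C@@H]1CO1 | starting material
2 | isopropenylmagnesium bromide | C=C(C)[Mg]Br | starting material
3 | (2S)-1-chloro-4-methylpent-4-en-2-ol | ClC[C@@H](O)CC(C)=C | intermediate
4 | (2S)-2-(2-methylprop-2-en-1-yl)oxirane | C=C(C)C[C@H]1CO1 | intermediate
5 | (4S)-6-methylhept-6-en-1-yn-4-ol | C=C(C)C[C@H](O)CC#C | intermediate
6 | tert-butyl{[(4S)-6-methylhept-6-en-1-yn-4-yl]oxy}diphenylsilane | C=C(C)C[C@H](O[Si](c1ccccc1)(c1ccccc1)C(C)(C)C)CC#C | intermediate
7 | (E)-alkenyldimethylalane from methylalumination of 6 | C=C(C)C[C@H](O[Si](c1ccccc1)(c1ccccc1)C(C)(C)C)C/C(C)=C/[Al](C)C | intermediate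
8 | tert-butyl{[(1E,4S)-1-iodo-2,6-dimethylhepta-1,6-dien-4-yl]oxy}diphenylsilane | C=C(C)C[C@H](O[Si](c1ccccc1)(c1ccccc1)C(C)(C)C)C/C(C)=C/I | intermediate
9 | (triisopropylsilyl)acetylene | C#C[Si](C(C)C)(C(C)C)C(C)C | starting material
10 | tert-butyl{[(3E,6S)-4,8-dimethyl-1-[tri(propan-2-yl)silyl]nona-3,8-dien-1-yn-6-yl]oxy}diphenylsilane | C=C(C)C[C@H](O[Si](c1ccccc1)(c1ccccc1)C(C)(C)C)C/C(C)=C/C#C[Si](C(C)C)(C(C)C)C(C)C | intermediate
11 | tertiary C1 cation from protonation of 10 | C[C+](C)C[C@H](O[Si](c1ccccc1)(c1ccccc1)C(C)(C)C)C/C(C)=C/C#C[Si](C(C)C)(C(C)C)C(C)C | intermediate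
12 | cyclised tertiary C5 cation | C[C+]1C(C#C[Si](C(C)C)(C(C)C)C(C)C)C(C)(C)C[C@H](O[Si](c2ccccc2)(c2ccccc2)C(C)(C)C)C1 | intermediate
13 | tert-butyl{[(1R)-3,5,5-trimethyl-4-{[tri(propan-2-yl)silyl]ethynyl}cyclohex-3-en-1-yl]oxy}diphenylsilane | CC1=C(C#C[Si](C(C)C)(C(C)C)C(C)C)C(C)(C)C[C@H](O[Si](c2ccccc2)(c2ccccc2)C(C)(C)C)C1 | intermediate
14 | (1R)-4-ethynyl-3,5,5-trimethylcyclohex-3-en-1-ol | CC1=C(C#C)C(C)(C)C[C@H](O)C1 | intermediate
15 | pent-4-yn-1-ol | C#CCCCO | starting material
16 | (E)-alkenyldimethylalane dimethylaluminium alkoxide from 15 | C[Al](C)/C=C(\C)CCCO[Al](C)C | intermediate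
17 | (4E)-5-iodo-4-methylpent-4-en-1-ol | OCCC/C(C)=C/I | intermediate
18 | tert-butyl{[(4E)-5-iodo-4-methylpent-4-en-1-yl]oxy}dimethylsilane | CC(C)(C)[Si](C)(C)OCCC/C(C)=C/I | intermediate
19 | tert-butyldimethyl{[(4E,6E)-4-methyl-7-(tributylstannyl)hepta-4,6-dien-1-yl]oxy}silane | CC(C)(C)[Si](C)(C)OCCC/C(C)=C/C=C/[Sn](CCCC)(CCCC)CCCC | intermediate
20 | prop-2-yn-1-ol | C#CCO | starting material
21 | (E)-alkenyldimethylalane dimethylaluminium alkoxide from 20 | C[Al](C)/C=C(\C)CO[Al](C)C | intermediate
22 | (2E)-3-iodo-2-methylprop-2-en-1-ol | OC/C(C)=C/I | intermediate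
23 | (2E,4E,6E)-10-{[tert-butyl(dimethyl)silyl]oxy}-2,7-dimethyldeca-2,4,6-trien-1-ol | OC/C(C)=C/C=C/C=C(\C)CCCO[Si](C)(C)C(C)(C)C | intermediate
24 | (2E,4E,6E)-10-{[tert-butyl(dimethyl)silyl]oxy}-2,7-dimethyldeca-2,4,6-trienal | O=C/C(C)=C/C=C/C=C(\C)CCCO[Si](C)(C)C(C)(C)C | intermediate
25 | tert-butyl{[(4E,6E,8E)-4,9-dimethylundeca-4,6,8-trien-10-yn-1-yl]oxy}dimethylsilane | C#C/C(C)=C/C=C/C=C(\C)CCCO[Si](C)(C)C(C)(C)C | intermediate
26 | propyne | CC#C | starting material
27 | (1E)-2-bromo-1-iodoprop-1-ene | C/C(Br)=C\I | intermediate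
28 | (E)-alkenylzirconocene chloride from hydrozirconation of 25 | Cl[Zr](/C=C/C(C)=C/C=C/C=C(\C)CCCO[Si](C)(C)C(C)(C)C)(C1C=CC=C1)C1C=CC=C1 | intermediate
29 | (E)-alkenylzinc chloride from 28 | Cl[Zn]/C=C/C(C)=C/C=C/C=C(\C)CCCO[Si](C)(C)C(C)(C)C | intermediate
30 | {[(4E,6E,8E,10E,12E)-13-bromo-4,9-dimethyltetradeca-4,6,8,10,12-pentaen-1-yl]oxy}(tert-butyl)dimethylsilane | Br/C(C)=C/C=C/C(C)=C/C=C/C=C(\C)CCCO[Si](C)(C)C(C)(C)C | intermediate
31 | (1R)-4-[(3E,5E,7E,9E,11E)-15-{[tert-butyl(dimethyl)silyl]oxy}-3,7,12-trimethylpentadeca-3,5,7,9,11-pentaen-1-yn-1-yl]-3,5,5-trimethylcyclohex-3-en-1-ol | CC1=C(C#C/C(C)=C/C=C/C(C)=C/C=C/C=C(\C)CCCO[Si](C)(C)C(C)(C)C)C(C)(C)C[C@H](O)C1 | intermediate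
32 | (1R)-4-[(3E,5E,7E,9E,11E)-15-hydroxy-3,7,12-trimethylpentadeca-3,5,7,9,11-pentaen-1-yn-1-yl]-3,5,5-trimethylcyclohex-3-en-1-ol | CC1=C(C#C/C(C)=C/C=C/C(C)=C/C=C/C=C(\C)CCCO)C(C)(C)C[C@H](O)C1 | target

**Step count and risk**

Total step count: 19 (ring fragment steps 1–8, pentaenyl fragment steps 9–17, assembly steps 18–19).
Longest linear sequence: 10 steps (steps 1–8, 18, 19).

Steps most likely to fail:

1. Step 7 (Proposed new method). The acid may protonate the enyne or the silyl-capped alkyne instead of the isopropenyl group. The cyclised cation may also end by proton loss toward C4, after which the then allylic silyl ether can ionise, or the acid may strip the silyl groups before ring closure. The fallback uses only known chemistry, takes the ring from the chiral pool and attaches the alkyne by cross-coupling; it sets out from compound 9 and comes back to the route at compound 13. Commercial (4R,6R)-4-hydroxy-2,2,6-trimethylcyclohexan-1-one F1 would be silylated (TBDPSCl, imidazole, DMF) to (4R,6R)-4-{[tert-butyl(diphenyl)silyl]oxy}-2,2,6-trimethylcyclohexan-1-one F2. LDA (THF, −78 °C) removes the only enolisable proton and PhNTf2 traps the enolate as (4R)-4-{[tert-butyl(diphenyl)silyl]oxy}-2,6,6-trimethylcyclohex-1-en-1-yl trifluoromethanesulfonate F3, which erases the methyl-bearing centre. Sonogashira coupling of F3 with 9 (Pd(PPh3)4, CuI, Et3N, DMF) should then give 13.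

2. Step 17. Site selectivity between the carbon–iodine and carbon–bromine bonds of 27 may be lost, both vicinal halogens may be eliminated after oxidative addition, or the polyenylmetal may homocouple. The fallback makes the C9 halide by hydrometalation instead of delivering it with a dihalide; it sets out from compound 25 (through its hydrozirconation product 28) and comes back at compound 31, bypassing 30. Intermediate 28 would be quenched with I2 to tert-butyl{[(4E,6E,8E,10E)-11-iodo-4,9-dimethylundeca-4,6,8,10-tetraen-1-yl]oxy}dimethylsilane F4. Sonogashira coupling of F4 with propyne 26 (Pd(PPh3)4, CuI, Et3N) would give tert-butyl{[(4E,6E,8E,10E)-4,9-dimethyltetradeca-4,6,8,10-tetraen-12-yn-1-yl]oxy}dimethylsilane F5. Hydrozirconation with Cp2Zr(H)Cl is expected to place zirconium on the methyl-bearing alkyne carbon, remote from the polyene as with other 1,3-enynes, giving the (E)-pentaenylzirconocene chloride F6, and iodinolysis would give tert-butyl{[(4E,6E,8E,10E,12E)-13-iodo-4,9-dimethyltetradeca-4,6,8,10,12-pentaen-1-yl]oxy}dimethylsilane F7. F7 would be coupled with 14 under the conditions of step 18 to give 31.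

3. Step 18. Copper-mediated oxidative dimerisation may consume the alkyne, and prolonged exposure to amine, copper and warmth may isomerise the pentaene while the hindered bromide couples slowly. The fallback replaces the copper acetylide generated in the flask by an isolated organotin nucleophile; it sets out from compound 14 and comes back at compound 31. Compound 14 would be doubly deprotonated (LiHMDS, THF, −78 °C) and stannylated with Bu3SnCl, the O–Sn bond being cleaved on aqueous work-up, to give (1R)-3,5,5-trimethyl-4-[(tributylstannyl)ethynyl]cyclohex-3-en-1-ol F8. A copper-free, base-free Stille coupling of F8 with 30 (PdCl2(MeCN)2, DMF, rt, dark) should give 31.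

**Further compounds**
F1 | step 7 | (4R,6R)-4-hydroxy-2,2,6-trimethylcyclohexan-1-one | O=C1C(C)(C)C[C@H](O)C[C@H]1C
F2 | step 7 | (4R,6R)-4-{[tert-butyl(diphenyl)silyl]oxy}-2,2,6-trimethylcyclohexan-1-one | O=C1C(C)(C)C[C@H](O[Si](c2ccccc2)(c2ccccc2)C(C)(C)C)C[C@H]1C
F3 | step 7 | (4R)-4-{[tert-butyl(diphenyl)silyl]oxy}-2,6,6-trimethylcyclohex-1-en-1-yl trifluoromethanesulfonate | CC1=C(OS(=O)(=O)C(F)(F)F)C(C)(C)C[C@H](O[Si](c2ccccc2)(c2ccccc2)C(C)(C)C)C1
F4 | step 17 | tert-butyl{[(4E,6E,8E,10E)-11-iodo-4,9-dimethylundeca-4,6,8,10-tetraen-1-yl]oxy}dimethylsilane | I/C=C/C(C)=C/C=C/C=C(\C)CCCO[Si](C)(C)C(C)(C)C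
F5 | step 17 | tert-butyl{[(4E,6E,8E,10E)-4,9-dimethyltetradeca-4,6,8,10-tetraen-12-yn-1-yl]oxy}dimethylsilane | CC#C/C=C/C(C)=C/C=C/C=C(\C)CCCO[Si](C)(C)C(C)(C)C
F6 | step 17 | (E)-pentaenylzirconocene chloride from hydrozirconation of F5 | Cl[Zr](/C(C)=C/C=C/C(C)=C/C=C/C=C(\C)CCCO[Si](C)(C)C(C)(C)C)(C1C=CC=C1)C1C=CC=C1
F7 | step 17 | tert-butyl{[(4E,6E,8E,10E,12E)-13-iodo-4,9-dimethyltetradeca-4,6,8,10,12-pentaen-1-yl]oxy}dimethylsilane | I/C(C)=C/C=C/C(C)=C/C=C/C=C(\C)CCCO[Si](C)(C)C(C)(C)C
F8 | step 18 | (1R)-3,5,5-trimethyl-4-[(tributylstannyl)ethynyl]cyclohex-3-en-1-ol | CC1=C(C#C[Sn](CCCC)(CCCC)CCCC)C(C)(C)C[C@H](O)C1
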